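The teal flask is the one asked about. It has been followed to 2 h, and the question stands at 4.0 h.

| flask | starting material | remark | time |
|---|---|---|---|
| teal | 0.62 M | the very flask that is asked about, followed so far |  |
| grey | 1.2 M | run made earlier |  |
| flask | 0.62 M |  | 4.0 h |

- teal (time / min: target / %, over-reaction product / %): 10.0: 12.0, 0.9; 20.0: 17.9, 0; 30.0: 24.4, 0; 60.0: 34.3, 4.2; 120: 33.7, 9.7
- grey (time / h: target / %, over-reaction product / %): 0.250: 14.6, 0.6; 0.667: 28.8, 0; 1.33: 36.1, 0.3; 2.00: 36.6, 7.1; 3.00: 32.9, 10.7

(readings scatter by 1 percentage point)

- which holds at 4.0 h: what has brought the reaction to rest, or that it has not come to rest (it is still moving / forward and back rates have come level / all of the starting material has reacted)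
- the target standing at 4.0 h, as a percentage of the starting material charged
- the over-reaction product standing at 4.0 h, as a percentage of the starting material charged

- a species is counted by the starting material in it: one idle adduct counts as two
- amounts and yields of target count idle adduct too
- steps thought possible: starting material <-> target + by-product; target -> over-reaction product; target <-> isomer of the product; starting material + target <-> idle adduct
- in an amount of target, one idle adduct counts as one target
- the reaction counts as stopped when no species that holds the starting material changes by six tenths of a point or more over the second half of the time

I fold the teal run into one number. Over its last interval the over-reaction product gains 5.5 percentage points while the target stands near 34.0%. As a pseudo-first-order drain, that reads 0.162 h⁻¹. Multiplied by the 2.00 h still to run, it gives 0.324, the drain number: the drain rate times the time left, the natural logarithm of how far unfed target falls.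

So, taking the target as unfed from here on, I expect teal's target at 24.4% and its over-reaction product at 19.0%. That estimated gain of 9.3 points is larger than a reading's scatter, so I call teal still moving.

Is one number enough? The grey run's last interval reads 0.104 h⁻¹, but each gain carries 1.4 points of scatter, so my figure is not firm.

The forecast says it is still moving, with target 26% and over-reaction product 17.5%, on the grounds that “The over-reaction product keeps growing and nothing suggests that it reverses”. Its product figure lies below mine.

The teal flask gives: it is still moving, target 26.3%, over-reaction product 25.3%.

    starting material ⇌ target + by-product (K = 0.0680 M, k = 0.0120 min⁻¹)
    target → over-reaction product (k = 0.0340 min⁻¹)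
    target ⇌ isomer of the product (K = 1.20, k = 0.00980 min⁻¹)
    starting material + target ⇌ idle adduct, settled at all times (K = 51.0 L mol⁻¹)

In the teal flask, half of the turnover of starting material into target up to the asked time is done by 0.560 h, and starting material stands at 24.1% after 2.00 h. From then to 4.00 h the idle adduct falls from 59.3% to 46.0% while the over-reaction product gains 15 points, against the 9.3 points that I estimated from 0.324.

For the teal flask left until 1.5 h, the drain number from the 1 h reading is 0.0809, which gives an estimated 6.87% of over-reaction product. The computed flask gives 6.57%.

Readings and results stem from a simulated flask on assumed constants; noise was put on by code.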